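Minutes of the meeting on the new flask. It opened on an impossibility: the share of J in J plus G at 2.0 min cannot be read from the earlier runs, for the first reading of the summer run comes later, at 10.0 min, and that of the dawn run at 20.0 min.

| setting | dawn | summer | flask |
|---|---|---|---|
| D | 1.4 M | 2.2 M | 1.0 M |
| remark | run made earlier | run made earlier |  |
| time |  |  | 2.5 h |

- dawn (time / min: J / %, G / %): 20.0: 3.9, 4.1; 40.0: 9.2, 9.0; 60.0: 10.9, 11.7; 80.0: 15.3, 12.7; 90.0: 19.7, 13.8; 120: 21.9, 15.6
- summer (time / min: J / %, G / %): 10.0: 2.9, 2.6; 15.0: 4.9, 3.5; 25.0: 6.5, 6.1; 40.0: 8.9, 8.3; 80.0: 15.9, 11.8; 120: 20.5, 13.0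

(each reading ± 1 percentage point)

* share of J in J plus G at 2.0 min
* share of J in J plus G at 15 min
* share of J in J plus G at 2.5 h



The forecaster argued that the two runs overlap, that “the percentages should carry over”, and gave 46.5%, 49% and 62%. I objected that the share of J (its selectivity against G), pooled over the readings at 80.0 min and 120 min, is 56.8% in the dawn run and higher, 59.5%, in the summer run, and I reckoned S = 0.0335 M⁻¹, the charge slope: the rise of that share, as a fraction, per molar of D charged. A colleague noted that readings scattering by 1 percentage point make S a weak reading. I still took the forecast's late figure as standing for the middle charge of the runs, 1.80 M, which brings the flask down to 59.3% at 2.5 h, below the forecast; for the early shares I offered no figure of my own.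

The flask gives 25.0% at 2.0 min, 41.9% at 15 min and 59.1% at 2.5 h, and by S the late gap of 2.9 points below the forecast is worth 0.866 M of charge.

    D + G → L (k = 0.00911 M⁻¹ min⁻¹)
    D ⇌ Z (K = 0.590, k = 0.364 min⁻¹)
    D → G (k = 0.00480 min⁻¹)
    G ⇌ J (K = 24.6, k = 0.00285 min⁻¹)
    Z → J (k = 0.00597 min⁻¹)

At 2.5 h in the flask, D has a half-life of 2.4 h by the making of G and a longer one, 6.7 h, by its loss with G to L. G, which stands at 18.8% in the flask at 2.50 h, is then made 1.31 times as fast as it is lost, each step taken net. For the same flask with 2.5 M of D, S gives 64.2%; the computed share at 2.5 h is higher, 65.6%.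

The numbers in the tables are calculated on assumed constants; noise was put on by code.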